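Each lactone ring (O1, C2=O, C3–OH, C4, C5H2) is disconnected between C4 and C5. C5 sits on the ester oxygen O1 and C4 carries a benzyl group, so C5 can be an acyloxymethyl radical and C4 the inner carbon of a styrene. A 5-exo radical cyclisation of an iodomethyl (S)-2-hydroxy-4-arylbut-3-enoate closes the lactone, forms C4–C5 and sets C4 from the C3 carbinol in one operation, shown first for the lactone whose C4 benzyl ring enters the biaryl. C3 is then made quaternary by benzylation of the lactone enediolate anti to the C4 benzyl. Two such bromo lactones are joined by borylation/Suzuki coupling; hydrogenolysis frees the phenols.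

Key step: step 5

Remark on numbering: in each lactone the ring atoms are O1, C2 (C=O), C3 (C–OH), C4 (CH) and C5 (OCH2). Unit B is the lactone whose C4 benzyl ring lies in the biaryl; unit A is the lactone whose C3 benzyl ring lies in the biaryl.

Assumption: in steps 3 and 9 the (S)-configured diphosphine is taken to deliver the 2S carbinol; should the sense prove opposite, the antipodal ligand is used with no other change.

Step 1
Reactants: 1 5-bromovanillin
Product: 2 4-(benzyloxy)-3-bromo-5-methoxybenzaldehyde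
Conditions: BnBr, K2CO3, DMF, 60 °C
Reagents that add atoms: benzyl bromide, BrCc1ccccc1
Why: Williamson ether synthesis on the phenoxide; the aldehyde and the aryl bromide are inert to K2CO3.

Step 2
Reactants: 2 4-(benzyloxy)-3-bromo-5-methoxybenzaldehyde; 3 pyruvic acid
Product: 4 (E)-4-[4-(benzyloxy)-3-bromo-5-methoxyphenyl]-2-oxobut-3-enoic acid
Conditions: KOH, MeOH/H2O, 0 °C to rt; then 1 M HCl
Reagents that add atoms: none
Why: Claisen–Schmidt aldol condensation of the non-enolisable aldehyde with the pyruvate enolate; dehydration should give the conjugated E alkene as its potassium salt before acidification.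

Step 3
Reactants: 4 (E)-4-[4-(benzyloxy)-3-bromo-5-methoxyphenyl]-2-oxobut-3-enoic acid
Product: 5 (S,E)-4-[4-(benzyloxy)-3-bromo-5-methoxyphenyl]-2-hydroxybut-3-enoic acid
Conditions: [RuCl(benzene)((S)-SunPhos)]Cl (1 mol %), H2 (20 bar), THF, 50 °C; recrystallisation
Reagents that add atoms: none
Why: Asymmetric hydrogenation of the ketone of a 2-oxo acid by a ruthenium atropisomeric-diphosphine catalyst sets the carbinol (2S) through ligand control of the face of hydride delivery to the chelated keto acid, while the styrene, aryl bromide and benzyl ether should survive at this temperature; recrystallisation is planned to raise the enantiomeric purity.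

Step 4
Reactants: 5 (S,E)-4-[4-(benzyloxy)-3-bromo-5-methoxyphenyl]-2-hydroxybut-3-enoic acid
Product: 6 chloromethyl (S,E)-4-[4-(benzyloxy)-3-bromo-5-methoxyphenyl]-2-hydroxybut-3-enoate
Conditions: ClCH2OSO2Cl, NaHCO3, Bu4NHSO4 (cat.), CH2Cl2/H2O, rt
Reagents that add atoms: chloromethyl chlorosulfate, ClCOS(Cl)(=O)=O
Why: Ester formation by phase-transfer O-alkylation of the carboxylate; the neutral secondary alcohol is a much poorer nucleophile and the weak base should not enolise the carbinol centre.

Step 5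
Reactants: 6 chloromethyl (S,E)-4-[4-(benzyloxy)-3-bromo-5-methoxyphenyl]-2-hydroxybut-3-enoate
Product: 8 (3S,4R)-4-[4-(benzyloxy)-3-bromo-5-methoxybenzyl]-3-hydroxyoxolan-2-one, via iodomethyl ester 7 (not isolated)
Conditions: NaI, acetone, rt, dark; solvent exchange; then Bu3SnH (1.3 equiv), AIBN (cat.), syringe pump, PhH (0.01 M), 80 °C
Reagents that add atoms: sodium iodide, [Na+].[I-] (supplies only the iodine of intermediate 7; product 8 gains nothing but hydrogen, from Bu3SnH)
Why: Bu3Sn• takes iodine from 7 to give the acyloxymethyl radical at C5, which adds to C4 of the C4=CH–aryl double bond; the benzylic radical formed is reduced by Bu3SnH, which carries the chain. The closest known reaction type is the tin hydride mediated reductive 5-exo cyclisation of halomethyl alkenoates to γ-lactones. The lactone ring (O1, C2, C3, C4, C5) closes in the 5-exo-trig mode. The new stereocentre C4 is set by the C3 carbinol: in the chair-like transition state the C3 hydroxyl sits pseudo-equatorial and C5 adds to the alkene face that places the forming benzyl group trans to OH, so the 3S centre should give 4R. The step needs exo over 6-endo closure, ring closure before hydrogen transfer to the C5 radical, and survival of the aryl bromide; the aryl group on the outer alkene carbon makes exo attack lead to a benzylic radical and speeds addition enough to offset the poorly populated ester rotamer in which C5 lies syn to C3, slow hydride addition keeps premature reduction down, and the alkyl iodide reacts with the stannyl radical much faster than the aryl bromide. The minor cis lactone would lead into the enantiomeric series after step 7 and is to be removed by chromatography here.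

Step 6
Reactants: 9 4-(benzyloxy)-3-methoxybenzyl alcohol
Product: 10 4-(benzyloxy)-3-methoxybenzyl bromide
Conditions: PBr3, CH2Cl2, 0 °C
Reagents that add atoms: phosphorus tribromide, BrP(Br)Br
Why: Bromination of a benzylic alcohol through its phosphite ester; the aryl benzyl ether is stable at 0 °C.

Step 7
Reactants: 8 (3S,4R)-4-[4-(benzyloxy)-3-bromo-5-methoxybenzyl]-3-hydroxyoxolan-2-one; 10 4-(benzyloxy)-3-methoxybenzyl bromide
Product: 11 (3R,4R)-4-[4-(benzyloxy)-3-bromo-5-methoxybenzyl]-3-[4-(benzyloxy)-3-methoxybenzyl]-3-hydroxyoxolan-2-one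
Conditions: LiN(iPr)2 (2.2 equiv), THF, −78 °C; then 10, DMPU, −78 to −40 °C; AcOH quench
Reagents that add atoms: none
Why: Diastereoselective C-alkylation of the α-hydroxy lactone enediolate (dianion): the planar C3 is benzylated on the face anti to the C4 benzyl group, so the new benzyl should end trans to the C4 benzyl and OH cis to it (3R), the old C3 configuration being erased and re-set from C4; the aryl bromide should tolerate the amide base at −78 °C.

Step 8
Reactants: 12 4-(benzyloxy)-3-methoxybenzaldehyde; 3 pyruvic acid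
Product: 13 (E)-4-[4-(benzyloxy)-3-methoxyphenyl]-2-oxobut-3-enoic acid
Conditions: KOH, MeOH/H2O, 0 °C to rt; then 1 M HCl
Reagents that add atoms: none
Why: Claisen–Schmidt aldol condensation as in step 2, giving the E keto acid.

Step 9
Reactants: 13 (E)-4-[4-(benzyloxy)-3-methoxyphenyl]-2-oxobut-3-enoic acid
Product: 14 (S,E)-4-[4-(benzyloxy)-3-methoxyphenyl]-2-hydroxybut-3-enoic acid
Conditions: [RuCl(benzene)((S)-SunPhos)]Cl (1 mol %), H2 (20 bar), THF, 50 °C; recrystallisation
Reagents that add atoms: none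
Why: Asymmetric ketone hydrogenation as in step 3; the ligand sets the 2S carbinol and the styrene should be retained.

Step 10
Reactants: 14 (S,E)-4-[4-(benzyloxy)-3-methoxyphenyl]-2-hydroxybut-3-enoic acid
Product: 15 chloromethyl (S,E)-4-[4-(benzyloxy)-3-methoxyphenyl]-2-hydroxybut-3-enoate
Conditions: ClCH2OSO2Cl, NaHCO3, Bu4NHSO4 (cat.), CH2Cl2/H2O, rt
Reagents that add atoms: chloromethyl chlorosulfate, ClCOS(Cl)(=O)=O
Why: Phase-transfer O-alkylation of the carboxylate as in step 4.

Step 11
Reactants: 15 chloromethyl (S,E)-4-[4-(benzyloxy)-3-methoxyphenyl]-2-hydroxybut-3-enoate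
Product: 17 (3S,4R)-4-[4-(benzyloxy)-3-methoxybenzyl]-3-hydroxyoxolan-2-one, via iodomethyl ester 16 (not isolated)
Conditions: NaI, acetone, rt, dark; solvent exchange; then Bu3SnH (1.3 equiv), AIBN (cat.), syringe pump, PhH (0.01 M), 80 °C
Reagents that add atoms: sodium iodide, [Na+].[I-] (supplies only the iodine of intermediate 16; product 17 gains nothing but hydrogen, from Bu3SnH)
Why: Finkelstein exchange and the same tin hydride mediated 5-exo-trig cyclisation of the acyloxymethyl radical as in step 5; C4 (R) should again be set trans to the C3 hydroxyl by the chair-like transition state.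

Step 12
Reactants: 2 4-(benzyloxy)-3-bromo-5-methoxybenzaldehyde
Product: 18 [4-(benzyloxy)-3-bromo-5-methoxyphenyl]methanol
Conditions: NaBH4, MeOH/THF, 0 °C
Reagents that add atoms: none
Why: Hydride reduction of the aldehyde by NaBH4; aryl bromide and benzyl ether are untouched.

Step 13
Reactants: 18 [4-(benzyloxy)-3-bromo-5-methoxyphenyl]methanol
Product: 19 4-(benzyloxy)-3-bromo-5-methoxybenzyl bromide
Conditions: PBr3, CH2Cl2, 0 °C
Reagents that add atoms: phosphorus tribromide, BrP(Br)Br
Why: Bromination of the benzylic alcohol through its phosphite ester, as in step 6.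

Step 14
Reactants: 17 (3S,4R)-4-[4-(benzyloxy)-3-methoxybenzyl]-3-hydroxyoxolan-2-one; 19 4-(benzyloxy)-3-bromo-5-methoxybenzyl bromide
Product: 20 (3R,4R)-3-[4-(benzyloxy)-3-bromo-5-methoxybenzyl]-4-[4-(benzyloxy)-3-methoxybenzyl]-3-hydroxyoxolan-2-one
Conditions: LiN(iPr)2 (2.2 equiv), THF, −78 °C; then 19, DMPU, −78 to −40 °C; AcOH quench
Reagents that add atoms: none
Why: Diastereoselective C-alkylation of the lactone enediolate anti to the C4 benzyl group as in step 7, giving the 3R quaternary carbinol; the benzylic bromide reacts and the aryl bromide stays.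

Step 15
Reactants: 20 (3R,4R)-3-[4-(benzyloxy)-3-bromo-5-methoxybenzyl]-4-[4-(benzyloxy)-3-methoxybenzyl]-3-hydroxyoxolan-2-one; 11 (3R,4R)-4-[4-(benzyloxy)-3-bromo-5-methoxybenzyl]-3-[4-(benzyloxy)-3-methoxybenzyl]-3-hydroxyoxolan-2-one
Product: 22 tetra-O-benzyl ether of the target (biaryl bond between the C3 benzyl ring of unit A and the C4 benzyl ring of unit B), via pinacol boronate 21 (not isolated)
Conditions: 20, B2pin2, Pd(dppf)Cl2 (5 mol %), KOAc, 1,4-dioxane, 90 °C; then 11, K3PO4, H2O, 90 °C; 1 M HCl work-up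
Reagents that add atoms: bis(pinacolato)diboron, CC1(C)OB(OC1(C)C)B1OC(C)(C)C(C)(C)O1 (supplies only the boryl group of intermediate 21; none of its atoms remain in 22)
Why: Miyaura borylation of 20 followed in the same pot by Suzuki–Miyaura coupling with 11 should form the 2,2'-dioxygenated biaryl bond between two different aryl bromides; the tertiary alcohols need no protection and the acidic work-up recloses any lactone opened by the base.

Step 16
Reactants: 22 tetra-O-benzyl ether of the target
Product: 23 CNP0218652.1 (target)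
Conditions: H2 (1 atm), Pd/C, EtOAc/MeOH, rt
Reagents that add atoms: none
Why: Hydrogenolysis of the four aryl benzyl ethers; lactones, tertiary alcohols and the biaryl are inert and no stereocentre is touched.

Compound list

1 | 5-bromovanillin (3-bromo-4-hydroxy-5-methoxybenzaldehyde) | O=Cc1cc(OC)c(O)c(Br)c1 | starting material
2 | 4-(benzyloxy)-3-bromo-5-methoxybenzaldehyde | O=Cc1cc(OC)c(OCc2ccccc2)c(Br)c1 | intermediate
3 | pyruvic acid | CC(=O)C(O)=O | starting material
4 | (E)-4-[4-(benzyloxy)-3-bromo-5-methoxyphenyl]-2-oxobut-3-enoic acid | OC(=O)C(=O)/C=C/c1cc(OC)c(OCc2ccccc2)c(Br)c1 | intermediate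
5 | (S,E)-4-[4-(benzyloxy)-3-bromo-5-methoxyphenyl]-2-hydroxybut-3-enoic acid | OC(=O)[C@@H](O)/C=C/c1cc(OC)c(OCc2ccccc2)c(Br)c1 | intermediate
6 | chloromethyl (S,E)-4-[4-(benzyloxy)-3-bromo-5-methoxyphenyl]-2-hydroxybut-3-enoate | ClCOC(=O)[C@@H](O)/C=C/c1cc(OC)c(OCc2ccccc2)c(Br)c1 | intermediate
7 | iodomethyl (S,E)-4-[4-(benzyloxy)-3-bromo-5-methoxyphenyl]-2-hydroxybut-3-enoate | ICOC(=O)[C@@H](O)/C=C/c1cc(OC)c(OCc2ccccc2)c(Br)c1 | intermediate
8 | (3S,4R)-4-[4-(benzyloxy)-3-bromo-5-methoxybenzyl]-3-hydroxyoxolan-2-one | COc1cc(C[C@@H]2COC(=O)[C@H]2O)cc(Br)c1OCc1ccccc1 | intermediate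
9 | 4-(benzyloxy)-3-methoxybenzyl alcohol | OCc1ccc(OCc2ccccc2)c(OC)c1 | starting material
10 | 4-(benzyloxy)-3-methoxybenzyl bromide | BrCc1ccc(OCc2ccccc2)c(OC)c1 | intermediate
11 | (3R,4R)-4-[4-(benzyloxy)-3-bromo-5-methoxybenzyl]-3-[4-(benzyloxy)-3-methoxybenzyl]-3-hydroxyoxolan-2-one | COc1cc(C[C@@H]2COC(=O)[C@@]2(O)Cc2ccc(OCc3ccccc3)c(OC)c2)cc(Br)c1OCc1ccccc1 | intermediate
12 | 4-(benzyloxy)-3-methoxybenzaldehyde | O=Cc1ccc(OCc2ccccc2)c(OC)c1 | starting material
13 | (E)-4-[4-(benzyloxy)-3-methoxyphenyl]-2-oxobut-3-enoic acid | OC(=O)C(=O)/C=C/c1ccc(OCc2ccccc2)c(OC)c1 | intermediate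
14 | (S,E)-4-[4-(benzyloxy)-3-methoxyphenyl]-2-hydroxybut-3-enoic acid | OC(=O)[C@@H](O)/C=C/c1ccc(OCc2ccccc2)c(OC)c1 | intermediate
15 | chloromethyl (S,E)-4-[4-(benzyloxy)-3-methoxyphenyl]-2-hydroxybut-3-enoate | ClCOC(=O)[C@@H](O)/C=C/c1ccc(OCc2ccccc2)c(OC)c1 | intermediate
16 | iodomethyl (S,E)-4-[4-(benzyloxy)-3-methoxyphenyl]-2-hydroxybut-3-enoate | ICOC(=O)[C@@H](O)/C=C/c1ccc(OCc2ccccc2)c(OC)c1 | intermediate
17 | (3S,4R)-4-[4-(benzyloxy)-3-methoxybenzyl]-3-hydroxyoxolan-2-one | COc1cc(C[C@@H]2COC(=O)[C@H]2O)ccc1OCc1ccccc1 | intermediate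
18 | [4-(benzyloxy)-3-bromo-5-methoxyphenyl]methanol | OCc1cc(OC)c(OCc2ccccc2)c(Br)c1 | intermediate
19 | 4-(benzyloxy)-3-bromo-5-methoxybenzyl bromide | BrCc1cc(OC)c(OCc2ccccc2)c(Br)c1 | intermediate
20 | (3R,4R)-3-[4-(benzyloxy)-3-bromo-5-methoxybenzyl]-4-[4-(benzyloxy)-3-methoxybenzyl]-3-hydroxyoxolan-2-one | COc1cc(C[C@@H]2COC(=O)[C@@]2(O)Cc2cc(OC)c(OCc3ccccc3)c(Br)c2)ccc1OCc1ccccc1 | intermediate
21 | pinacol boronate of 20 (Bpin in place of Br) | COc1cc(C[C@@H]2COC(=O)[C@@]2(O)Cc2cc(OC)c(OCc3ccccc3)c(B3OC(C)(C)C(C)(C)O3)c2)ccc1OCc1ccccc1 | intermediate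
22 | tetra-O-benzyl ether of the target | COc1cc(C[C@@H]2COC(=O)[C@@]2(O)Cc2cc(OC)c(OCc3ccccc3)c(-c3cc(C[C@@H]4COC(=O)[C@@]4(O)Cc4ccc(OCc5ccccc5)c(OC)c4)cc(OC)c3OCc3ccccc3)c2)ccc1OCc1ccccc1 | intermediate
23 | CNP0218652.1: two (3R,4R)-3-hydroxy-3,4-bis(4-hydroxy-3-methoxybenzyl)oxolan-2-one units joined ortho to the phenol OH, between the C3 benzyl ring of one and the C4 benzyl ring of the other | COc1cc(C[C@@H]2COC(=O)[C@@]2(O)Cc2cc(OC)c(O)c(-c3cc(C[C@@H]4COC(=O)[C@@]4(O)Cc4ccc(O)c(OC)c4)cc(OC)c3O)c2)ccc1O | target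

Total step count: 16. Longest linear sequence: 8 steps (steps 1, 2, 3, 4, 5, 7, 15, 16). Steps 11 and 14 repeat the chemistry of steps 5 and 7 and are not counted separately below.

Steps most likely to fail

Step 5. The C5 radical may be reduced before it cyclises, because ring closure needs the minor ester rotamer. Facial selectivity at C4 may be modest, and the iodomethyl ester may alkylate the neighbouring hydroxyl while it waits for the hydride. The fallback keeps the same C4–C5 ring closure but moves the tether from the ester oxygen to the C3 oxygen, as a temporary silicon ring; it sets out from compound 4 and comes back at compound 11. With the tether on the C3 oxygen, the ester and not the hydroxyl is the exocyclic group that the new benzyl avoids, so the opposite carbinol configuration is needed for 4R. Compound 4 is therefore hydrogenated with the antipodal ligand to the (R)-hydroxy acid F1, which is esterified (MeI, KHCO3, DMF) to the methyl ester F2. Silylation with BrCH2SiMe2Cl and imidazole gives the (bromomethyl)dimethylsilyl ether F3. Bu3SnH/AIBN in benzene at 80 °C should close the oxasilolane F4 by 5-exo attack of the Si–CH2 radical on C4, with the ester and the new benzyl trans. Tamao oxidation (H2O2, KF, KHCO3) gives the diol ester F5, which lactonises with catalytic TsOH to the cis hydroxy lactone F6, the C3 epimer of 8 with the same 4R centre. F6 is taken through the conditions of step 7, where its enediolate is identical to that of 8, and gives 11.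

Step 7. Dianion formation may be incomplete, the alkoxide oxygen may be benzylated in competition with C3, and the strong amide base may attack the aryl bromide ring. The fallback replaces the dianion by a mono-anion of an O-protected lactone; it sets out from compound 8 and comes back at compound 11. Compound 8 is silylated (TBSOTf, 2,6-lutidine) to the silyl ether F7. Its enolate, made with the weaker base KN(SiMe3)2 at −78 °C, is benzylated with 10 anti to the C4 benzyl to give the quaternary silyl ether F8. Bu4NF/AcOH then frees the tertiary alcohol to give 11.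

Step 15. The hindered ortho-alkoxy boronate may protodeboronate or homocouple in the one-pot sequence, and the aqueous base may open the lactones during a slow coupling. The fallback makes the biaryl bond with a small, isolable boronate and attaches the second lactone by the enediolate alkylation already used; it sets out from compounds 18, 11 and 17 and comes back at compound 22. Compound 18 is borylated (B2pin2, Pd(dppf)Cl2, KOAc) to the benzylic alcohol boronate F9. Suzuki–Miyaura coupling of F9 with 11 (Pd(OAc)2, SPhos, K3PO4, toluene/H2O) gives the biaryl benzylic alcohol F10. CBr4/PPh3 converts only its primary benzylic hydroxyl into the biaryl benzylic bromide F11. The enediolate of 17, made as in step 14 with one further equivalent of base for the tertiary hydroxyl of F11, is alkylated with F11 to give 22.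

Further compounds

F1 | step 5 | (R,E)-4-[4-(benzyloxy)-3-bromo-5-methoxyphenyl]-2-hydroxybut-3-enoic acid | OC(=O)[C@H](O)/C=C/c1cc(OC)c(OCc2ccccc2)c(Br)c1
F2 | step 5 | methyl (R,E)-4-[4-(benzyloxy)-3-bromo-5-methoxyphenyl]-2-hydroxybut-3-enoate | COC(=O)[C@H](O)/C=C/c1cc(OC)c(OCc2ccccc2)c(Br)c1
F3 | step 5 | methyl (R,E)-4-[4-(benzyloxy)-3-bromo-5-methoxyphenyl]-2-{[(bromomethyl)dimethylsilyl]oxy}but-3-enoate | COC(=O)[C@H](O[Si](C)(C)CBr)/C=C/c1cc(OC)c(OCc2ccccc2)c(Br)c1
F4 | step 5 | methyl (4S,5R)-4-[4-(benzyloxy)-3-bromo-5-methoxybenzyl]-2,2-dimethyl-1,2-oxasilolane-5-carboxylate | COc1cc(C[C@@H]2C[Si](C)(C)O[C@H]2C(=O)OC)cc(Br)c1OCc1ccccc1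
F5 | step 5 | methyl (2R,3R)-4-[4-(benzyloxy)-3-bromo-5-methoxyphenyl]-2-hydroxy-3-(hydroxymethyl)butanoate | COC(=O)[C@H](O)[C@@H](CO)Cc1cc(OC)c(OCc2ccccc2)c(Br)c1
F6 | step 5 | (3R,4R)-4-[4-(benzyloxy)-3-bromo-5-methoxybenzyl]-3-hydroxyoxolan-2-one | COc1cc(C[C@@H]2COC(=O)[C@@H]2O)cc(Br)c1OCc1ccccc1
F7 | step 7 | (3S,4R)-4-[4-(benzyloxy)-3-bromo-5-methoxybenzyl]-3-[(tert-butyldimethylsilyl)oxy]oxolan-2-one | COc1cc(C[C@@H]2COC(=O)[C@H]2O[Si](C)(C)C(C)(C)C)cc(Br)c1OCc1ccccc1
F8 | step 7 | (3R,4R)-4-[4-(benzyloxy)-3-bromo-5-methoxybenzyl]-3-[4-(benzyloxy)-3-methoxybenzyl]-3-[(tert-butyldimethylsilyl)oxy]oxolan-2-one | COc1cc(C[C@@H]2COC(=O)[C@@]2(O[Si](C)(C)C(C)(C)C)Cc2ccc(OCc3ccccc3)c(OC)c2)cc(Br)c1OCc1ccccc1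
F9 | step 15 | [4-(benzyloxy)-3-methoxy-5-(4,4,5,5-tetramethyl-1,3,2-dioxaborolan-2-yl)phenyl]methanol | OCc1cc(OC)c(OCc2ccccc2)c(B2OC(C)(C)C(C)(C)O2)c1
F10 | step 15 | (3R,4R)-4-{[2',6-bis(benzyloxy)-5'-(hydroxymethyl)-3',5-dimethoxybiphenyl-3-yl]methyl}-3-[4-(benzyloxy)-3-methoxybenzyl]-3-hydroxyoxolan-2-one | COc1cc(C[C@@H]2COC(=O)[C@@]2(O)Cc2ccc(OCc3ccccc3)c(OC)c2)cc(-c2cc(CO)cc(OC)c2OCc2ccccc2)c1OCc1ccccc1
F11 | step 15 | (3R,4R)-4-{[2',6-bis(benzyloxy)-5'-(bromomethyl)-3',5-dimethoxybiphenyl-3-yl]methyl}-3-[4-(benzyloxy)-3-methoxybenzyl]-3-hydroxyoxolan-2-one | COc1cc(C[C@@H]2COC(=O)[C@@]2(O)Cc2ccc(OCc3ccccc3)c(OC)c2)cc(-c2cc(CBr)cc(OC)c2OCc2ccccc2)c1OCc1ccccc1
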